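**Plan**

- Retrosynthesis: the side-chain C=C is cut by a Wittig disconnection. Ring B (C1' O-aryl, C2' OH, C4' CH3, C6' side chain) is then cut at C1'–C6' and C3'–C4'. The ether O–C1' bond goes back to a ring A phenol and chloroacetone. Ring A (C1 CO2H, C2 OMe, C3 side chain, C6 O) loses its C1–CO2H bond (ortho-lithiation) and its benzylic C–C bond (Grignard addition).
- Enabling feature: ring B is a 2-aryloxyphenol. C1'(OAr)–C2'(OH)–C3'(H) maps onto an aryloxyacetone and C4'(CH3)–C5'(H)–C6'(masked CHO) onto an alkynone, so the diaryl ether oxygen can be alkylated at sp3 carbon before ring B exists.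
- Forward order: ring A is elaborated from 4-hydroxy-2-methoxybenzaldehyde (isobutyl carbinol, carboxyl group, acetonyl ether, acetate). Ring B is then annulated onto the ether carbon with 5,5-diethoxypent-3-yn-2-one. The acetal is opened and the enone chain is attached last.
- Stereochemistry: the single (S) center comes from a Corey–Bakshi–Shibata reduction of the aryl isobutyl ketone and is carried through unchanged. The (E)-alkene comes from a stabilised ylide.
- Remark: the benzylic alcohol is acetylated only after the phenol oxygen has been alkylated, because a phenoxide para to a benzylic acetate would ionise to a quinone methide.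

Key step: step 12

**Route**

Step 1
Reactants: 1 4-hydroxy-2-methoxybenzaldehyde
Product: 2 2-methoxy-4-{[2-(trimethylsilyl)ethoxy]methoxy}benzaldehyde
Conditions: SEMCl, i-Pr2NEt, CH2Cl2, 0 °C → rt
Reagents that add atoms: 2-(trimethylsilyl)ethoxymethyl chloride (SEMCl), C[Si](C)(C)CCOCCl
Why: Williamson-type O-alkylation of the acidic phenol gives an acetal ether that survives Grignard, borane and organolithium reagents, directs the later ortho-lithiation and can be removed by fluoride without acid.

Step 2
Reactants: 2 2-methoxy-4-{[2-(trimethylsilyl)ethoxy]methoxy}benzaldehyde; 3 isobutylmagnesium bromide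
Product: 4 rac-1-(2-methoxy-4-{[2-(trimethylsilyl)ethoxy]methoxy}phenyl)-3-methylbutan-1-ol
Conditions: THF, 0 °C; then H2O
Reagents that add atoms: none
Why: Grignard 1,2-addition to the aryl aldehyde installs the isobutyl chain; the racemic center is erased in the next step.

Step 3
Reactants: 4 rac-1-(2-methoxy-4-{[2-(trimethylsilyl)ethoxy]methoxy}phenyl)-3-methylbutan-1-ol
Product: 5 1-(2-methoxy-4-{[2-(trimethylsilyl)ethoxy]methoxy}phenyl)-3-methylbutan-1-one
Conditions: Dess–Martin periodinane, CH2Cl2, 0 °C → rt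
Reagents that add atoms: none
Why: Dess–Martin oxidation of a secondary benzylic alcohol to the aryl ketone is fast and mild enough for the SEM acetal.

Step 4
Reactants: 5 1-(2-methoxy-4-{[2-(trimethylsilyl)ethoxy]methoxy}phenyl)-3-methylbutan-1-one
Product: 6 (S)-1-(2-methoxy-4-{[2-(trimethylsilyl)ethoxy]methoxy}phenyl)-3-methylbutan-1-ol
Conditions: (R)-2-methyl-CBS-oxazaborolidine [(R)-1-methyl-3,3-diphenyltetrahydro-1H,3H-pyrrolo[1,2-c][1,3,2]oxazaborole] (cat.), BH3·SMe2, THF, −20 °C; MeOH quench
Reagents that add atoms: none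
Why: Corey–Bakshi–Shibata reduction, in which the (R)-oxazaborolidine binds borane and the ketone with the aryl group as the large substituent and delivers hydride to the face that gives the (S)-carbinol (the (S)-catalyst is known to give (R)-1-arylalkanols).

Step 5
Reactants: 6 (S)-1-(2-methoxy-4-{[2-(trimethylsilyl)ethoxy]methoxy}phenyl)-3-methylbutan-1-ol
Product: 8 (S)-3-(1-hydroxy-3-methylbutyl)-2-methoxy-6-{[2-(trimethylsilyl)ethoxy]methoxy}benzoic acid, via dilithio alkoxide aryllithium 7 (not isolated)
Conditions: n-BuLi (2.3 equiv), TMEDA, THF, −20 → 0 °C; CO2, −78 °C → rt; cold 0.5 M HCl to pH 4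
Reagents that add atoms: carbon dioxide, O=C=O
Why: Directed ortho-metalation, in which the first equivalent of base forms the alkoxide and the second removes the only ring proton flanked by two ether oxygens (OMe and OSEM), followed by carboxylation of the aryllithium, which leaves the alkoxide-bearing stereocenter untouched.

Step 6
Reactants: 8 (S)-3-(1-hydroxy-3-methylbutyl)-2-methoxy-6-{[2-(trimethylsilyl)ethoxy]methoxy}benzoic acid
Product: 9 allyl (S)-3-(1-hydroxy-3-methylbutyl)-2-methoxy-6-{[2-(trimethylsilyl)ethoxy]methoxy}benzoate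
Conditions: allyl bromide, KHCO3, DMF, rt
Reagents that add atoms: allyl bromide, C=CCBr
Why: SN2 O-alkylation of the carboxylate (hydrogencarbonate does not deprotonate the secondary alcohol) gives an ester that masks the acid during phenol alkylation and is later removable under neutral conditions.

Step 7
Reactants: 9 allyl (S)-3-(1-hydroxy-3-methylbutyl)-2-methoxy-6-{[2-(trimethylsilyl)ethoxy]methoxy}benzoate
Product: 10 allyl (S)-6-hydroxy-3-(1-hydroxy-3-methylbutyl)-2-methoxybenzoate
Conditions: Bu4NF, THF, rt → 45 °C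
Reagents that add atoms: none
Why: Fluoride-induced fragmentation of the SEM ether (attack at silicon, loss of ethene and formaldehyde) frees the phenol without acid, which the electron-rich benzylic carbinol would not tolerate (SN1 ionisation).

Step 8
Reactants: 10 allyl (S)-6-hydroxy-3-(1-hydroxy-3-methylbutyl)-2-methoxybenzoate; 11 chloroacetone
Product: 12 allyl (S)-3-(1-hydroxy-3-methylbutyl)-2-methoxy-6-(2-oxopropoxy)benzoate
Conditions: K2CO3, KI (cat.), acetone, 50 °C
Reagents that add atoms: none
Why: Williamson ether synthesis at the sp3 carbon of chloroacetone with the salicylate phenoxide; carbonate is too weak to start a Dieckmann-type closure onto the hindered ester, and the benzylic hydroxyl (a poor leaving group) is still free at this stage.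

Step 9
Reactants: 12 allyl (S)-3-(1-hydroxy-3-methylbutyl)-2-methoxy-6-(2-oxopropoxy)benzoate
Product: 13 allyl (S)-3-(1-acetoxy-3-methylbutyl)-2-methoxy-6-(2-oxopropoxy)benzoate
Conditions: Ac2O, pyridine, DMAP (cat.), CH2Cl2, 0 °C → rt
Reagents that add atoms: acetic anhydride, CC(=O)OC(C)=O
Why: DMAP-catalysed O-acylation of the secondary alcohol proceeds with retention at the (S) center and is safe now that the para oxygen is an ether.

Step 10
Reactants: 13 allyl (S)-3-(1-acetoxy-3-methylbutyl)-2-methoxy-6-(2-oxopropoxy)benzoate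
Product: 14 (S)-3-(1-acetoxy-3-methylbutyl)-2-methoxy-6-(2-oxopropoxy)benzoic acid
Conditions: Pd(PPh3)4 (cat.), morpholine, THF, rt; cold dilute citric acid work-up
Reagents that add atoms: none
Why: Tsuji–Trost deallylation, in which zerovalent palladium ionises the allyl ester to a π-allyl complex that morpholine traps, frees the acid under conditions that harm neither the acetate nor the ketone.

Step 11
Reactants: 15 3,3-diethoxyprop-1-yne
Product: 18 5,5-diethoxypent-3-yn-2-one, via lithium 3,3-diethoxyprop-1-ynide 16 (not isolated), via lithium hemiaminal alkoxide 17 (not isolated)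
Conditions: n-BuLi, THF, −78 °C; N-methoxy-N-methylacetamide, −78 → 0 °C; H2O (pH 7 buffer)
Reagents that add atoms: N-methoxy-N-methylacetamide, CON(C)C(C)=O
Why: Weinreb ketone synthesis with a lithium acetylide, in which the chelated tetrahedral adduct persists until the quench, so the ynone is not attacked a second time and the acetal is untouched.

Step 12
Reactants: 14 (S)-3-(1-acetoxy-3-methylbutyl)-2-methoxy-6-(2-oxopropoxy)benzoic acid; 18 5,5-diethoxypent-3-yn-2-one
Product: 21 (S)-3-(1-acetoxy-3-methylbutyl)-6-[2-(diethoxymethyl)-6-hydroxy-4-methylphenoxy]-2-methoxybenzoic acid, via acyclic Michael adduct 19 (not isolated), via cyclic aldol adduct 20 (not isolated)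
Conditions: Cs2CO3 (3 equiv), 4 Å molecular sieves, MeCN, rt → 60 °C, 18 (1.2 equiv) added slowly; work-up at pH 5 (phosphate–citrate buffer)
Reagents that add atoms: none
Why: Cs2CO3 first turns 14 into its cesium carboxylate (so no ester is left for a Dieckmann-type closure to a benzofuranone) and then reversibly deprotonates the aryloxy-bearing methylene C1', which adds in conjugate fashion to the alkyne terminus C6' of 18 to give dienone 19 (C1'–C6' bond). After the enone geometry equilibrates through the C1' dienolate, the methyl ketone enolate (C3') attacks the C4' carbonyl in a 6-(enolendo)-exo-trig aldol closure to 20 (C3'–C4' bond), and E1cB loss of water followed by keto–enol tautomerisation gives the phenol of ring B without an oxidant. The closest known reaction type is the base-mediated Michael–aldol [3+3] benzannulation of ketones bearing two enolisable α-positions with alkynones. No stereocenter is created (the C1' center of 19 and 20 disappears on aromatisation) and the (S)-acetate is a spectator. Two selectivities are needed: the Michael addition must go through C1' and not C3', which the higher acidity of the ArO–CH2 group and the single electrophilic terminus of the ynone secure; and the ring must close from C3' onto C4' and not from the ynone methyl onto C2', which is favoured but not guaranteed, because C2' is shielded by the fully substituted C1', the diethoxymethyl group and the neighbouring carboxylate, whereas C4' is an unhindered acetyl carbonyl and the C3'–H bonds are acidified by the α-aryloxy ketone. The sieves take up the water formed, so the acetate and the acetal should survive.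

Step 13
Reactants: 21 (S)-3-(1-acetoxy-3-methylbutyl)-6-[2-(diethoxymethyl)-6-hydroxy-4-methylphenoxy]-2-methoxybenzoic acid
Product: 22 (S)-3-(1-acetoxy-3-methylbutyl)-6-(2-formyl-6-hydroxy-4-methylphenoxy)-2-methoxybenzoic acid
Conditions: AcOH–THF–H2O (3:1:1), rt
Reagents that add atoms: water, O
Why: Acid-catalysed acetal hydrolysis through the benzylic oxocarbenium ion is far faster in aqueous acetic acid than ionisation of the benzylic acetate, so only the aldehyde is unmasked.

Step 14
Reactants: 22 (S)-3-(1-acetoxy-3-methylbutyl)-6-(2-formyl-6-hydroxy-4-methylphenoxy)-2-methoxybenzoic acid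
Product: 23 (S)-3-(1-acetoxy-3-methylbutyl)-6-{2-hydroxy-4-methyl-6-[(E)-3-oxobut-1-en-1-yl]phenoxy}-2-methoxybenzoic acid
Conditions: Ph3P=CHC(O)CH3 (3 equiv), CH2Cl2, rt → 40 °C; cold dilute citric acid wash
Reagents that add atoms: 1-(triphenylphosphoranylidene)propan-2-one, CC(=O)C=P(c1ccccc1)(c1ccccc1)c1ccccc1
Why: Wittig olefination with a stabilised ylide should give the (E)-enone; the excess ylide covers the equivalent protonated by the carboxylic acid, and the phenol does not interfere.

**Compound list**

1 | 4-hydroxy-2-methoxybenzaldehyde | COc1cc(O)ccc1C=O | starting material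
2 | 2-methoxy-4-{[2-(trimethylsilyl)ethoxy]methoxy}benzaldehyde | COc1cc(OCOCC[Si](C)(C)C)ccc1C=O | intermediate
3 | isobutylmagnesium bromide | CC(C)C[Mg]Br | starting material
4 | rac-1-(2-methoxy-4-{[2-(trimethylsilyl)ethoxy]methoxy}phenyl)-3-methylbutan-1-ol | COc1cc(OCOCC[Si](C)(C)C)ccc1C(O)CC(C)C | intermediate
5 | 1-(2-methoxy-4-{[2-(trimethylsilyl)ethoxy]methoxy}phenyl)-3-methylbutan-1-one | COc1cc(OCOCC[Si](C)(C)C)ccc1C(=O)CC(C)C | intermediate
6 | (S)-1-(2-methoxy-4-{[2-(trimethylsilyl)ethoxy]methoxy}phenyl)-3-methylbutan-1-ol | COc1c([C@H](CC(C)C)O)ccc(OCOCC[Si](C)(C)C)c1 | intermediate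
7 | lithium (S)-1-(3-lithio-2-methoxy-4-{[2-(trimethylsilyl)ethoxy]methoxy}phenyl)-3-methylbutan-1-olate | COc1c([C@H](CC(C)C)O[Li])ccc(OCOCC[Si](C)(C)C)c1[Li] | intermediate
8 | (S)-3-(1-hydroxy-3-methylbutyl)-2-methoxy-6-{[2-(trimethylsilyl)ethoxy]methoxy}benzoic acid | COc1c([C@H](CC(C)C)O)ccc(OCOCC[Si](C)(C)C)c1C(=O)O | intermediate
9 | allyl (S)-3-(1-hydroxy-3-methylbutyl)-2-methoxy-6-{[2-(trimethylsilyl)ethoxy]methoxy}benzoate | COc1c([C@H](CC(C)C)O)ccc(OCOCC[Si](C)(C)C)c1C(=O)OCC=C | intermediate
10 | allyl (S)-6-hydroxy-3-(1-hydroxy-3-methylbutyl)-2-methoxybenzoate | COc1c([C@H](CC(C)C)O)ccc(O)c1C(=O)OCC=C | intermediate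
11 | chloroacetone | CC(=O)CCl | starting material
12 | allyl (S)-3-(1-hydroxy-3-methylbutyl)-2-methoxy-6-(2-oxopropoxy)benzoate | COc1c([C@H](CC(C)C)O)ccc(OCC(C)=O)c1C(=O)OCC=C | intermediate
13 | allyl (S)-3-(1-acetoxy-3-methylbutyl)-2-methoxy-6-(2-oxopropoxy)benzoate | COc1c([C@H](CC(C)C)OC(C)=O)ccc(OCC(C)=O)c1C(=O)OCC=C | intermediate
14 | (S)-3-(1-acetoxy-3-methylbutyl)-2-methoxy-6-(2-oxopropoxy)benzoic acid | COc1c([C@H](CC(C)C)OC(C)=O)ccc(OCC(C)=O)c1C(=O)O | intermediate
15 | 3,3-diethoxyprop-1-yne | C#CC(OCC)OCC | starting material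
16 | lithium 3,3-diethoxyprop-1-ynide | [Li]C#CC(OCC)OCC | intermediate
17 | lithium 5,5-diethoxy-2-[methoxy(methyl)amino]pent-3-yn-2-olate | CCOC(OCC)C#CC(C)(O[Li])N(C)OC | intermediate
18 | 5,5-diethoxypent-3-yn-2-one | CCOC(OCC)C#CC(C)=O | intermediate
19 | (S)-3-(1-acetoxy-3-methylbutyl)-6-{[4-(diethoxymethyl)-2,6-dioxohept-4-en-3-yl]oxy}-2-methoxybenzoic acid (C1' epimers, alkene isomers) | COc1c([C@H](CC(C)C)OC(C)=O)ccc(OC(C(C)=O)C(=CC(C)=O)C(OCC)OCC)c1C(=O)O | intermediate
20 | (S)-3-(1-acetoxy-3-methylbutyl)-6-{[2-(diethoxymethyl)-4-hydroxy-4-methyl-6-oxocyclohex-2-en-1-yl]oxy}-2-methoxybenzoic acid (ring diastereomers) | COc1c([C@H](CC(C)C)OC(C)=O)ccc(OC2C(=O)CC(C)(O)C=C2C(OCC)OCC)c1C(=O)O | intermediate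
21 | (S)-3-(1-acetoxy-3-methylbutyl)-6-[2-(diethoxymethyl)-6-hydroxy-4-methylphenoxy]-2-methoxybenzoic acid | COc1c([C@H](CC(C)C)OC(C)=O)ccc(Oc2c(O)cc(C)cc2C(OCC)OCC)c1C(=O)O | intermediate
22 | (S)-3-(1-acetoxy-3-methylbutyl)-6-(2-formyl-6-hydroxy-4-methylphenoxy)-2-methoxybenzoic acid | COc1c([C@H](CC(C)C)OC(C)=O)ccc(Oc2c(O)cc(C)cc2C=O)c1C(=O)O | intermediate
23 | (S)-3-(1-acetoxy-3-methylbutyl)-6-{2-hydroxy-4-methyl-6-[(E)-3-oxobut-1-en-1-yl]phenoxy}-2-methoxybenzoic acid | COc1c([C@H](CC(C)C)OC(C)=O)ccc(Oc2c(O)cc(C)cc2/C=C/C(C)=O)c1C(=O)O | target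

**Step count**

Total: 14 steps. Longest linear sequence: 13 steps (steps 1–10, then 12–14); the ynone 18 is made in one step (step 11).

**Steps most likely to fail**

1. Step 12 (ring B annulation). The ring may close in the other direction, with the enolate of the ynone-derived acetyl group attacking C2', which would give a para-hydroxy regioisomer. The ynone may also oligomerise under base, or be consumed by O-addition of the carboxylate or the product phenoxide.
 Fallback (sets out from phenol 10, comes back at aldehyde acid 22): the diaryl ether is made by nucleophilic aromatic substitution instead of annulation. 2-Fluoro-5-methylphenol is converted with SEMCl and i-Pr2NEt into trimethyl{2-[(2-fluoro-5-methylphenoxy)methoxy]ethyl}silane F1. This is lithiated next to fluorine (n-BuLi, THF, −78 °C) and formylated with DMF to 2-fluoro-5-methyl-3-{[2-(trimethylsilyl)ethoxy]methoxy}benzaldehyde F2. The phenoxide of 10 (K2CO3, DMF, 80 °C) displaces the fluoride ortho to the formyl group to give allyl (S)-6-(2-formyl-4-methyl-6-{[2-(trimethylsilyl)ethoxy]methoxy}phenoxy)-3-(1-hydroxy-3-methylbutyl)-2-methoxybenzoate F3. Acetylation (Ac2O, pyridine, DMAP) gives allyl (S)-3-(1-acetoxy-3-methylbutyl)-6-(2-formyl-4-methyl-6-{[2-(trimethylsilyl)ethoxy]methoxy}phenoxy)-2-methoxybenzoate F4. Bu4NF frees the ring B phenol as allyl (S)-3-(1-acetoxy-3-methylbutyl)-6-(2-formyl-6-hydroxy-4-methylphenoxy)-2-methoxybenzoate F5, and Pd(PPh3)4 with N-methylaniline as allyl acceptor removes the allyl ester to give 22, which enters step 14.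

2. Step 5 (ortho-lithiation and carboxylation). The lithium alkoxide may aggregate and slow the ring metalation, or direct it to the position next to the side chain, leading to incomplete or misplaced carboxylation.
 Fallback (sets out from carbinol 6, comes back at phenol 10): the hydroxyl is masked so that only one deprotonation is needed. TBSCl and imidazole give (S)-tert-butyl[1-(2-methoxy-4-{[2-(trimethylsilyl)ethoxy]methoxy}phenyl)-3-methylbutoxy]dimethylsilane F6. Lithiation between the two ether oxygens (s-BuLi, TMEDA, THF, −78 °C) and CO2 give (S)-3-{1-[(tert-butyldimethylsilyl)oxy]-3-methylbutyl}-2-methoxy-6-{[2-(trimethylsilyl)ethoxy]methoxy}benzoic acid F7. Allyl bromide and KHCO3 give allyl (S)-3-{1-[(tert-butyldimethylsilyl)oxy]-3-methylbutyl}-2-methoxy-6-{[2-(trimethylsilyl)ethoxy]methoxy}benzoate F8, and Bu4NF then removes both the SEM group and the silyl ether to give 10.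

3. Step 4 (enantioselective reduction). Facial selectivity may be poor because the ortho-methoxy group twists the aryl ring and can compete for the boron center, lowering the enantiomeric purity of the only stereocenter.
 Fallback (sets out from aldehyde 2, comes back at carbinol 6): the stereocenter is set by reagent-controlled allylboration instead of ketone reduction. (−)-B-Methallyldiisopinocampheylborane (from (−)-Ipc2BOMe and methallylmagnesium chloride; Et2O, −78 °C; then NaOH, H2O2), which attacks the Si face of aldehydes, should give (S)-1-(2-methoxy-4-{[2-(trimethylsilyl)ethoxy]methoxy}phenyl)-3-methylbut-3-en-1-ol F9. Hydrogenation of the 1,1-disubstituted alkene (H2, RhCl(PPh3)3, benzene–EtOH), which leaves the benzylic C–O bond intact, gives 6; steps 2 and 3 are then not needed.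

**Further compounds**

F1 | step 12 | trimethyl{2-[(2-fluoro-5-methylphenoxy)methoxy]ethyl}silane | Cc1ccc(F)c(OCOCC[Si](C)(C)C)c1
F2 | step 12 | 2-fluoro-5-methyl-3-{[2-(trimethylsilyl)ethoxy]methoxy}benzaldehyde | Cc1cc(C=O)c(F)c(OCOCC[Si](C)(C)C)c1
F3 | step 12 | allyl (S)-6-(2-formyl-4-methyl-6-{[2-(trimethylsilyl)ethoxy]methoxy}phenoxy)-3-(1-hydroxy-3-methylbutyl)-2-methoxybenzoate | COc1c([C@H](CC(C)C)O)ccc(Oc2c(OCOCC[Si](C)(C)C)cc(C)cc2C=O)c1C(=O)OCC=C
F4 | step 12 | allyl (S)-3-(1-acetoxy-3-methylbutyl)-6-(2-formyl-4-methyl-6-{[2-(trimethylsilyl)ethoxy]methoxy}phenoxy)-2-methoxybenzoate | COc1c([C@H](CC(C)C)OC(C)=O)ccc(Oc2c(OCOCC[Si](C)(C)C)cc(C)cc2C=O)c1C(=O)OCC=C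
F5 | step 12 | allyl (S)-3-(1-acetoxy-3-methylbutyl)-6-(2-formyl-6-hydroxy-4-methylphenoxy)-2-methoxybenzoate | COc1c([C@H](CC(C)C)OC(C)=O)ccc(Oc2c(O)cc(C)cc2C=O)c1C(=O)OCC=C
F6 | step 5 | (S)-tert-butyl[1-(2-methoxy-4-{[2-(trimethylsilyl)ethoxy]methoxy}phenyl)-3-methylbutoxy]dimethylsilane | COc1c([C@H](CC(C)C)O[Si](C)(C)C(C)(C)C)ccc(OCOCC[Si](C)(C)C)c1
F7 | step 5 | (S)-3-{1-[(tert-butyldimethylsilyl)oxy]-3-methylbutyl}-2-methoxy-6-{[2-(trimethylsilyl)ethoxy]methoxy}benzoic acid | COc1c([C@H](CC(C)C)O[Si](C)(C)C(C)(C)C)ccc(OCOCC[Si](C)(C)C)c1C(=O)O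
F8 | step 5 | allyl (S)-3-{1-[(tert-butyldimethylsilyl)oxy]-3-methylbutyl}-2-methoxy-6-{[2-(trimethylsilyl)ethoxy]methoxy}benzoate | COc1c([C@H](CC(C)C)O[Si](C)(C)C(C)(C)C)ccc(OCOCC[Si](C)(C)C)c1C(=O)OCC=C
F9 | step 4 | (S)-1-(2-methoxy-4-{[2-(trimethylsilyl)ethoxy]methoxy}phenyl)-3-methylbut-3-en-1-ol | COc1c([C@H](CC(C)=C)O)ccc(OCOCC[Si](C)(C)C)c1
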